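(All runs are simulated with constants of no real substance.)

A leftover first: at its last reading the spring run has 83.5 % of the charge not read as target, so these runs show us no end state, and we can reckon only how fast a flask starts.

| flask | substrate | temperature | remark | time |
|---|---|---|---|---|
| dawn | 0.89 M | 75 °C | run made earlier |  |
| spring | 0.89 M | 88 °C | run made earlier |  |
| cedar | 2.5 M | 80 °C |  | 3.0 min |
| alder | 0.80 M | 95 °C |  | 3.0 min |
| ash | 0.80 M | 80 °C |  | 3.0 min |
| elm | 2.5 M | 95 °C |  | 3.0 min |

- dawn (time / s: target / %): 20.0: 1.0; 40.0: 0.9; 50.0: 1.2; 80.0: 1.5; 90.0: 1.6; 120: 1.1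
- spring (time / s: target / %): 20.0: 1.7; 40.0: 2.3; 50.0: 4.0; 80.0: 7.0; 90.0: 8.3; 120: 16.5

(scatter of a reading: 0.5 percentage points)

- a reading or a percentage of target counts all its forms, free or not

- the flasks put in order of amount of target, in percent of the substrate charged, best first, at 3.0 min (cedar / alder / ash / elm)
- the amount of target, in percent of the substrate charged of the flask you put first, at 3.0 min
- the amount of target, in percent of the substrate charged of the flask you put last, at 3.0 min

Both runs were read at the same times and differ in temperature, so we take the heat ratio G, the sum of the spring readings over the sum of the dawn readings, as what the step from dawn's temperature T_d to spring's T_s multiplies target by. Let s be the dawn sum over the sum of the reading times. Our initial-rate line for target at temperature T and time t is then: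

Σ spring = 39.8 %, Σ dawn = 7.30 %, Σ t = 400 s

G = 5.45

y(T, t) = s · t · G^((T − T_d)/(T_s − T_d))

At dawn's temperature this gives 3.28 % at 3.0 min, and for ash at 80 °C it gives 6.31 %.

The objection is that spring bends upward. At 80.0 s the line gives 7.96 % against a reading of 7.0 %, which is near enough, but at 120 s it gives 11.9 % against 16.5 %. So the line serves up to about that 7.0 %: ash stands inside this range, and alder's 44.6 % does not, so we drop that number. A second objection is that ash holds less substrate than the runs, whose charges are equal; a percentage of the charge stays put if the start is first-order, so we let this pass. On this line ash, cooler than alder and elm, stands below both, but cedar at the same 80 °C gets the same percentage, a tie that the line leaves open, so we give ash 6.31 % and commit to neither a last place nor a top value.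

The forecast said elm > alder > cedar > ash, with 97 % first and 3.3 % last, the latter for ash, where our own figure is 6.31 %, and added “Elm and alder may be nearly tied”.

The simulation gives alder > elm > cedar > ash, with 43.1 % first and 6.41 % last.

    substrate + 2 target → 3 target (k = 0.570 M⁻² s⁻¹, Ea = 46.0 kJ mol⁻¹)
    substrate → target (k = 3.60 × 10⁻⁴ s⁻¹, Ea = 107 kJ mol⁻¹)
    2 substrate → homo dimer (k = 0.00670 M⁻¹ s⁻¹, Ea = 53.0 kJ mol⁻¹)
    crystals ⇌ target, rate k4*(cs4 - [target]) while solid is left; crystals form when [target] > cs4 (solubility = 0.260 M, k = 4.50 s⁻¹)
    (constants at 80 °C)

Ash stands at 6.41 % against our 6.31 %, and the same line with G gives 1.71 % for alder's recipe run at 70 °C, which gave 1.72 %. In alder itself, the step from 2 substrate to homo dimer had half of its turnover done by 0.307 min, and at 1.50 min, with substrate at 10.2 %, homo dimer stood at 56.7 % and target at 33.0 %. By 3.00 min homo dimer still stood at 56.9 % while target had reached 43.1 %, with 10.6 % of the charge as crystals.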